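I began by setting the reagent charged to this flask against what conversion can take from it.

| flask | starting material | reagent | free catalyst | remark |
|---|---|---|---|---|
| alder | 0.055 M | 0.121 M | 5.5 mM | run made earlier |
| larch | 0.083 M | 0.121 M | 5.5 mM | run made earlier |
| oak | 0.11 M | 0.121 M | 11 mM | run made earlier |
| flask | 0.11 M | 0.121 M | 5.5 mM |  |

- alder (time / h: target / %): 0.667: 0; 2.00: 0; 3.00: 1; 5.00: 3; 8.00: 5
- larch (time / h: target / %): 0.500: 1; 1.00: 1; 2.00: 0; 4.00: 3; 8.00: 7
- oak (time / h: target / %): 0.667: 2; 2.00: 0; 3.00: 2; 5.00: 7; 8.00: 14

(each reading ± 1.5 percentage points)

- steps under discussion: starting material + free catalyst <-> free catalyst + open intermediate; free catalyst + open intermediate <-> catalyst intermediate; reagent + catalyst intermediate -> free catalyst + target; 2 reagent -> self-condensation product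
- what has left starting material counts as converted, also if it is not yet product
- no earlier run changes the charge of reagent; that part of a forecast is a guess

* apparent order in free catalyst when 30% of the starting material are converted (percent change of the rate of making target for one percent more free catalyst charged)
* apparent order in reagent when 30% of the starting material are converted (percent change of the rate of making target for one percent more reagent charged)

Could making target thin the reagent by the moment asked about? Each target takes one reagent. If every converted starting material had become target at 30% conversion, the conversion claim, the share of the reagent charge that this conversion can take, would be 27.3%. So 72.7% of the charge stood free of that demand.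

What then sets the time to get there? Oak, with 11 mM of free catalyst and 0.11 M of starting material, read 14% target at 8.00 h, and larch, with 5.5 mM and 0.083 M, read 7%, each reading with a scatter of 1.5 percentage points. Two settings differ between these runs, so the pair gave me no clean ratio for free catalyst. I took free catalyst as the clock of the catalysed steps: more catalyst, proportionally less time to the same conversion, the same mixture there, and an order of one.

But self-condensation uses no catalyst, so it keeps ordinary time, and a shorter run should leave more reagent. I therefore committed to an order in free catalyst above one, by an amount I could not read, since no run measured reagent. For reagent, whose charge no run changes, I guessed below one.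

The forecast gave 1.05 (0.75 to 1.45) in free catalyst and 0.7 (0.3 to 1.1) in reagent, noting that “Both ring-opening and capture are catalysed”.

The flask gave 1.5 in free catalyst and 0.39 in reagent.

    starting material + free catalyst ⇌ free catalyst + open intermediate (K = 0.370, k = 7.40 /M/h)
    free catalyst + open intermediate ⇌ catalyst intermediate (K = 21.0 /M, k = 75.0 /M/h)
    reagent + catalyst intermediate → free catalyst + target (k = 14.0 /M/h)
    2 reagent → self-condensation product (k = 0.390 /M/h)

By 6.00 h the flask had lost 38.7% of its reagent, more than the whole claim of 27.3%, although the target made by then had taken 3.39%. In the run without self-condensation, the order in free catalyst fell from 1.5 to 1.0. A flask with doubled free catalyst has the same charges of reagent and starting material, hence the same claim of 27.3%, yet its rate of making target at 30% conversion stood at 2.69 times this flask's.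

Readings and results were computed for substances that don't exist, and the scatter is random.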